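**Retrosynthetic overview**

1. Feature: ring B holds the fully substituted C8=C9 alkene, with the C17 methyl on C8 and the C11–C12 link to the butenolide on C9. Cutting C12–C13 leaves a 2-methyl-1-vinylcyclohexene, the pattern that ring-closing enyne metathesis gives from an ethynyl group on C10 and a methallyl terminus on the C5 arm.
2. 26 ⇐ 25 (desilylation) ⇐ diene 22 + bromobutenolide 23 (C12–C13 by hydroboration and B-alkyl Suzuki coupling).
3. 22 ⇐ ring A enyne 21 by ring-closing enyne metathesis: C8=C9 closes ring B and the alkene CH2 becomes C12.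
4. 21 ⇐ lactol 17 + methallyl (C6–C7, reagent-controlled C6) ⇐ cis-fused lactone 15; C2 by hydroxyl-directed reduction, resolution through 1-phenylethylamides 13/14.
5. 15 ⇐ enone lactone 9 (alkynyl to C10 from the convex face) ⇐ β-keto ester 1 + enone 2. Ring order: ring A by annulation, a temporary lactone that fixes C4/C5, ring B by metathesis, butenolide attached last.

Key step: step 15

Remark on numbering: atom numbers are those of the labdane skeleton (ring A = C1–C5 and C10, ring B = C5–C10, C17 on C8, C19 = CH2O on C4, side chain C11–C16). β is the face of the C10 methyl, α the face of H5.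

Remark (assumption): compounds 3–9, 11 and 12 are racemic and 13 is a pair of diastereomers. Their SMILES show the enantiomer that leads to 26. Compounds 1, 2, 10, 18 and 23 are taken as purchased.

Step 1
Reactants: 1 ethyl 4-(benzyloxy)-3-oxobutanoate; 2 (E)-pent-3-en-2-one
Product: 4 ethyl 2-[(benzyloxy)methyl]-6-methyl-4-oxocyclohex-2-ene-1-carboxylate (racemic; cis/trans mixture), via Michael adduct 3 (not isolated)
Conditions: NaOEt (cat.), EtOH, 0 °C to rt; then pyrrolidine, AcOH, toluene, reflux with removal of water
Reagents that add atoms: none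
Why: Base-catalysed Michael addition of the β-keto ester to the enone and amine-mediated intramolecular aldol condensation of the methyl ketone onto the α-alkoxy ketone (Robinson-type annulation as used for Hagemann's ester) should build ring A, and the two stereocentres formed (C5, C10) need no control because C5 is corrected in step 3 and C10 is removed in step 5.

Step 2
Reactants: 4 enone ester
Product: 5 ethyl 2-[(benzyloxy)methyl]-2,6-dimethyl-4-oxocyclohexane-1-carboxylate (racemic; diastereomer mixture)
Conditions: Me2CuLi (from MeLi and CuI), Et2O, −20 to 0 °C; NH4Cl aq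
Reagents that add atoms: lithium dimethylcuprate, [Li+].C[Cu-]C
Why: Organocuprate conjugate addition to the β,β-disubstituted enone (known for Hagemann's ester) should create the quaternary C4 with its methyl and CH2OBn groups, and its face selectivity is irrelevant because the material is racemic and C5 is set relative to C4 in step 3.

Step 3
Reactants: 5 keto ester
Product: 7 cis-fused keto lactone 3a,7-dimethylhexahydro-2-benzofuran-1,5-dione (racemic; C10 epimers), via hydroxy ester 6 (not isolated)
Conditions: H2 (1 atm), Pd/C, EtOH, rt; filter; then NaOEt (cat.), EtOH, 50 °C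
Reagents that add atoms: none
Why: Hydrogenolysis of the benzyl ether followed by ethoxide-mediated epimerisation at C5 and lactonisation should funnel all isomers into the cis-fused γ-lactone, since only the isomer with C19 and C6 on the same face can close, which sets C5 relative to C4 (thermodynamic control through a cyclic constraint).

Step 4
Reactants: 7 keto lactone
Product: 8 trimethylsilyl enol ether of 7 (C1=C2, silyloxy on C2)
Conditions: LiN(iPr)2, THF, −78 °C; Me3SiCl, −78 to 0 °C
Reagents that add atoms: chlorotrimethylsilane, C[Si](C)(C)Cl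
Why: Kinetic enolisation with LiN(iPr)2 should take the C1 proton rather than the neopentyl C3 proton next to quaternary C4 (and rather than the less acidic lactone α-proton), and O-silylation gives the regiodefined silyl enol ether.

Step 5
Reactants: 8 silyl enol ether
Product: 9 enone lactone 3a,7-dimethyl-3a,4-dihydro-2-benzofuran-1,5(3H,7aH)-dione (racemic; C1=C10 enone with the methyl on C10)
Conditions: Pd(OAc)2 (cat.), O2 (1 atm), DMSO, 40 °C
Reagents that add atoms: none
Why: Saegusa oxidation (divalent palladium enolate, β-hydride elimination of H10) should give the C1=C10 enone, which erases the C10 stereocentre so that both epimers converge on one compound.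

Step 6
Reactants: 9 enone lactone; 10 trimethylsilylacetylene
Product: 12 7-ethynyl-3a,7-dimethylhexahydro-2-benzofuran-1,5-dione (racemic; ethynyl α and methyl β on C10), via C-silyl alkyne 11 (not isolated)
Conditions: 10, n-BuLi, Et2O, 0 °C, then Me2AlCl; Ni(acac)2 (cat.) reduced with iBu2AlH (cat.), Et2O, −5 °C to rt; KH2PO4 aq; then K2CO3 (cat.), MeOH, rt; dilute HCl
Reagents that add atoms: dimethyl[(trimethylsilyl)ethynyl]aluminium (made in the flask from 10), C[Al](C)C#C[Si](C)(C)C
Why: Conjugate addition of a dialkylaluminium acetylide under low-valent nickel catalysis (required because the enone is fixed s-trans) should place the alkynyl group on C10 from the convex α face, anti to the lactone ring fused at C4–C5, so that the C10 methyl ends β (substrate control by the bicyclic shape), and carbonate methanolysis then removes the C-silyl group.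

Step 7
Reactants: 12 ethynyl keto lactone
Product: 13 (S)-N-(1-phenylethyl)-2-ethynyl-6-(hydroxymethyl)-2,6-dimethyl-4-oxocyclohexane-1-carboxamide (two diastereomers)
Conditions: (S)-1-phenylethylamine, AlMe3, toluene, 0 to 60 °C; dilute HCl work-up
Reagents that add atoms: (S)-1-phenylethylamine, C[C@H](N)c1ccccc1
Why: Aminolysis of the lactone with the dimethylaluminium amide of (S)-1-phenylethylamine (a standard lactone-to-hydroxy-amide opening) frees the C19 hydroxyl needed in step 8 and turns the racemate into two diastereomeric amides for a classical resolution, while no stereocentre is formed and the acidic work-up hydrolyses any ketimine.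

Step 8
Reactants: 13 hydroxy amide ketone (both diastereomers)
Product: 14 (S)-N-(1-phenylethyl)-2-ethynyl-4-hydroxy-6-(hydroxymethyl)-2,6-dimethylcyclohexane-1-carboxamide with 2α-OH and the ring configuration of 26 (single diastereomer after separation)
Conditions: Me4NBH(OAc)3, MeCN/AcOH, −20 °C; separation of the diastereomers by crystallisation or chromatography
Reagents that add atoms: none
Why: Hydroxyl-directed reduction of Evans–Saksena type should exchange the reagent onto the C19 hydroxyl, which sits 1,3 to C2 on the β face, and deliver hydride internally to the β face of the ketone to set the 2α alcohol (a ketone without a neighbouring hydroxyl is not reduced by this reagent), and the diastereomer with the ring configuration of 26 is then separated and assigned against the known (S) centre.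

Step 9
Reactants: 14 diol amide
Product: 15 7-ethynyl-5-hydroxy-3a,7-dimethylhexahydro-2-benzofuran-1(3H)-one (single enantiomer; 2α-OH, cis-fused lactone)
Conditions: 2 M H2SO4, 1,4-dioxane, 80 °C
Reagents that add atoms: none
Why: Acid-promoted N-to-O acyl transfer onto the cis C19 hydroxyl should reclose the γ-lactone and release the resolving amine (the usual end of a lactone resolution through 1-phenylethylamides), with no stereocentre touched.

Step 10
Reactants: 15 hydroxy lactone
Product: 16 C2 tert-butyldimethylsilyl ether of 15
Conditions: tBuMe2SiOTf, 2,6-lutidine, CH2Cl2, −78 to 0 °C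
Reagents that add atoms: tert-butyldimethylsilyl triflate, CC(C)(C)[Si](C)(C)OS(=O)(=O)C(F)(F)F
Why: Silyl triflate with 2,6-lutidine should silylate the secondary C2 alcohol cleanly (O-silylation), the lactone and the terminal alkyne being inert.

Step 11
Reactants: 16 silyl ether lactone
Product: 17 lactol (C6 hemiacetal, anomer mixture)
Conditions: iBu2AlH, CH2Cl2, −78 °C; KNaC4H4O6 aq
Reagents that add atoms: none
Why: Partial reduction of the γ-lactone with iBu2AlH at −78 °C should stop at the lactol because the aluminium hemiacetal does not collapse at this temperature, which puts C6 at the aldehyde oxidation level.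

Step 12
Reactants: 17 lactol; 18 CH2=C(CH3)CH2MgCl (methallylmagnesium chloride)
Product: 19 diol: ring A with C10 ethynyl, 2α-OSiMe2tBu, free C19 CH2OH and a C5 (1S)-1-hydroxy-3-methylbut-3-enyl arm
Conditions: (−)-Ipc2BOMe and 18, Et2O, −78 °C to rt; then 17, Et2O, −78 °C to rt; NaOH aq, H2O2
Reagents that add atoms: (−)-B-methallyldiisopinocampheylborane (made in the flask from 18), CC(=C)CB([C@@H]1C[C@@H]2C[C@@H](C2(C)C)[C@H]1C)[C@@H]1C[C@@H]2C[C@@H](C2(C)C)[C@H]1C
Why: Brown asymmetric methallylboration acts on the hydroxy aldehyde in equilibrium with the lactol, and the chair transition state with the isopinocampheyl groups derived from (+)-α-pinene should add the methallyl group to the aldehyde face that gives the (6S) alcohol (reagent control, as found for α-branched aldehydes), forming C6–C7.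

Step 13
Reactants: 19 diol
Product: 20 C19 tert-butyldimethylsilyl ether with free C6 hydroxyl
Conditions: tBuMe2SiCl, imidazole, DMF, 0 °C
Reagents that add atoms: tert-butyldimethylsilyl chloride, CC(C)(C)[Si](C)(C)Cl
Why: The primary neopentyl C19 hydroxyl should silylate much faster than the secondary C6 hydroxyl flanked by two quaternary carbons (steric differentiation in O-silylation).

Step 14
Reactants: 20 alcohol
Product: 21 ring A enyne: C10 ethynyl, C5 (1S)-1-acetoxy-3-methylbut-3-enyl arm, 2α- and C19-OSiMe2tBu
Conditions: Ac2O, DMAP, pyridine, 40 °C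
Reagents that add atoms: acetic anhydride, CC(=O)OC(C)=O
Why: DMAP-catalysed acylation should acetylate the hindered secondary C6 alcohol with retention of configuration.

Step 15
Reactants: 21 ring A enyne
Product: 22 9-vinyl-8-methyl octalin (8,11-diene) with 6α-OAc, 2α- and C19-OSiMe2tBu
Conditions: second-generation Grubbs catalyst RuCl2(H2IMes)(PCy3)(=CHPh) (10 mol %), toluene (2 mM), 80 °C, argon, no ethylene
Reagents that add atoms: none
Why: A ruthenium alkylidene (the methylidene after the first turnover) adds to the terminal alkyne with C–C bond formation at C11, which leaves ruthenium on C9; this vinylcarbene closes onto the 1,1-disubstituted alkene through a ruthenacyclobutane, and cycloreversion forms C8=C9 while the alkene CH2 leaves on ruthenium and is delivered to C11 of the next molecule as C12. The closest known reaction type is ring-closing enyne metathesis of 1,7-enynes to 1-vinylcyclohexenes, including tetrasubstituted ring alkenes from 1,1-disubstituted alkene partners. Ring B closes in the exo mode to a six-membered ring that is trans-fused, since the C10 alkyne and the C5 arm are trans-diequatorial on ring A. No stereocentre is formed and none is touched. The step needs exo over endo closure (ruthenium on C11 would lead to a seven-membered ring with an exocyclic methylene) and it needs ring closure to outrun intermolecular trapping; the smaller ring, the insertion regiochemistry known from cross enyne metathesis and the proximity of the two arms favour the wanted path. Ethylene is left out on purpose, because it would convert the hindered alkyne into an acyclic 2-substituted butadiene that cannot close to the tetrasubstituted alkene, and high dilution takes over its role of suppressing alkyne oligomerisation.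

Step 16
Reactants: 22 diene; 23 4-bromofuran-2(5H)-one
Product: 25 bis-silyl ether of 26, via alkylborane 24 (not isolated)
Conditions: 9-BBN, THF, 0 °C to rt; then 23, Pd(dppf)Cl2 (cat.), AsPh3 (cat.), K3PO4 aq, DMF, rt
Reagents that add atoms: none
Why: 9-BBN should hydroborate only the monosubstituted C11=C12 alkene with boron on C12 (anti-Markovnikov, the tetrasubstituted C8=C9 alkene being inert), and B-alkyl Suzuki–Miyaura coupling of the alkylborane with the vinylogous acyl bromide under zerovalent palladium catalysis should join C12 to C13 while mild aqueous phosphate spares the acetate and the butenolide.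

Step 17
Reactants: 25 bis-silyl ether
Product: 26 target, 6α-acetoxy-2α,19-dihydroxylabda-8,13-diene with the C15 carbonyl/C16 oxymethylene butenolide, (2R,4S,5R,6S,10S) in labdane numbering
Conditions: HF·pyridine, pyridine, THF, 0 °C to rt
Reagents that add atoms: none
Why: Fluoride cleaves both silyl ethers (Si–F bond formation) under buffered conditions that should leave the acetate, the butenolide and the C8=C9 alkene untouched.

**Compound list**

1 | ethyl 4-(benzyloxy)-3-oxobutanoate | CCOC(=O)CC(=O)COCc1ccccc1 | starting material
2 | (E)-pent-3-en-2-one | C/C=C/C(C)=O | starting material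
3 | ethyl 2-[(benzyloxy)acetyl]-3-methyl-5-oxohexanoate (Michael adduct, diastereomer mixture) | CCOC(=O)C(C(C)CC(C)=O)C(=O)COCc1ccccc1 | intermediate (not isolated)
4 | ethyl 2-[(benzyloxy)methyl]-6-methyl-4-oxocyclohex-2-ene-1-carboxylate (racemic, cis/trans mixture) | CCOC(=O)C1C(C)CC(=O)C=C1COCc1ccccc1 | intermediate
5 | ethyl 2-[(benzyloxy)methyl]-2,6-dimethyl-4-oxocyclohexane-1-carboxylate (racemic, diastereomer mixture) | CCOC(=O)C1C(C)CC(=O)CC1(C)COCc1ccccc1 | intermediate
6 | ethyl 2-(hydroxymethyl)-2,6-dimethyl-4-oxocyclohexane-1-carboxylate (diastereomer mixture) | CCOC(=O)C1C(C)CC(=O)CC1(C)CO | intermediate (not isolated)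
7 | cis-fused keto lactone 3a,7-dimethylhexahydro-2-benzofuran-1,5-dione (racemic; lactone C6(=O)–O–C19 on the β face, C4 methyl α, C10 epimers) | CC1CC(=O)C[C@]2(C)COC(=O)[C@H]12 | intermediate
8 | trimethylsilyl enol ether of 7 (C1=C2) | CC1C=C(O[Si](C)(C)C)C[C@]2(C)COC(=O)[C@H]12 | intermediate
9 | enone lactone 3a,7-dimethyl-3a,4-dihydro-2-benzofuran-1,5(3H,7aH)-dione (racemic) | CC1=CC(=O)C[C@]2(C)COC(=O)[C@H]12 | intermediate
10 | trimethylsilylacetylene | C[Si](C)(C)C#C | starting material
11 | 3a,7-dimethyl-7-[(trimethylsilyl)ethynyl]hexahydro-2-benzofuran-1,5-dione (racemic; alkynyl α on C10) | C[Si](C)(C)C#C[C@@]1(C)CC(=O)C[C@]2(C)COC(=O)[C@H]12 | intermediate (not isolated)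
12 | 7-ethynyl-3a,7-dimethylhexahydro-2-benzofuran-1,5-dione (racemic; ethynyl α, C10 methyl β) | C#C[C@@]1(C)CC(=O)C[C@]2(C)COC(=O)[C@H]12 | intermediate
13 | (S)-N-(1-phenylethyl)-2-ethynyl-6-(hydroxymethyl)-2,6-dimethyl-4-oxocyclohexane-1-carboxamide (shown: diastereomer with the ring configuration of 26; formed together with the diastereomer of enantiomeric ring) | C#C[C@@]1(C)CC(=O)C[C@](C)(CO)[C@@H]1C(=O)N[C@@H](C)c1ccccc1 | intermediate
14 | (S)-N-(1-phenylethyl)-2-ethynyl-4-hydroxy-6-(hydroxymethyl)-2,6-dimethylcyclohexane-1-carboxamide (2α-OH, single diastereomer) | C#C[C@@]1(C)C[C@@H](O)C[C@](C)(CO)[C@@H]1C(=O)N[C@@H](C)c1ccccc1 | intermediate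
15 | 7-ethynyl-5-hydroxy-3a,7-dimethylhexahydro-2-benzofuran-1(3H)-one (single enantiomer, 2α-OH) | C#C[C@@]1(C)C[C@@H](O)C[C@]2(C)COC(=O)[C@H]12 | intermediate
16 | C2 tert-butyldimethylsilyl ether of 15 | C#C[C@@]1(C)C[C@@H](O[Si](C)(C)C(C)(C)C)C[C@]2(C)COC(=O)[C@H]12 | intermediate
17 | lactol from 16 (C6 hemiacetal, anomer mixture) | C#C[C@@]1(C)C[C@@H](O[Si](C)(C)C(C)(C)C)C[C@]2(C)COC(O)[C@H]12 | intermediate
18 | methallylmagnesium chloride | CC(=C)C[Mg]Cl | starting material
19 | diol: ring A with C10 ethynyl, 2α-OSiMe2tBu, C19 CH2OH and C5 (1S)-1-hydroxy-3-methylbut-3-enyl arm | C#C[C@@]1(C)C[C@@H](O[Si](C)(C)C(C)(C)C)C[C@](C)(CO)[C@@H]1[C@@H](O)CC(C)=C | intermediate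
20 | C19 tert-butyldimethylsilyl ether of 19 (free 6-OH) | C#C[C@@]1(C)C[C@@H](O[Si](C)(C)C(C)(C)C)C[C@](C)(CO[Si](C)(C)C(C)(C)C)[C@@H]1[C@@H](O)CC(C)=C | intermediate
21 | ring A enyne, key precursor: C10 ethynyl, C5 (1S)-1-acetoxy-3-methylbut-3-enyl arm, 2α- and C19-OSiMe2tBu | C#C[C@@]1(C)C[C@@H](O[Si](C)(C)C(C)(C)C)C[C@](C)(CO[Si](C)(C)C(C)(C)C)[C@@H]1[C@@H](OC(C)=O)CC(C)=C | intermediate
22 | 9-vinyl-8-methyl octalin (8,11-diene), 6α-OAc, 2α- and C19-OSiMe2tBu | CC(=O)O[C@H]1CC(C)=C(C=C)[C@@]2(C)C[C@@H](O[Si](C)(C)C(C)(C)C)C[C@](C)(CO[Si](C)(C)C(C)(C)C)[C@H]12 | intermediate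
23 | 4-bromofuran-2(5H)-one | BrC1=CC(=O)OC1 | starting material
24 | C12 9-borabicyclo[3.3.1]nonan-9-yl adduct of 22 | CC(=O)O[C@H]1CC(C)=C(CCB3C4CCCC3CCC4)[C@@]2(C)C[C@@H](O[Si](C)(C)C(C)(C)C)C[C@](C)(CO[Si](C)(C)C(C)(C)C)[C@H]12 | intermediate (not isolated)
25 | 2,19-bis(tert-butyldimethylsilyl) ether of 26 | CC(=O)O[C@H]1CC(C)=C(CCC3=CC(=O)OC3)[C@@]2(C)C[C@@H](O[Si](C)(C)C(C)(C)C)C[C@](C)(CO[Si](C)(C)C(C)(C)C)[C@H]12 | intermediate
26 | CNP0231903.1, 6α-acetoxy-2α,19-dihydroxylabda-8,13-diene butenolide, (2R,4S,5R,6S,10S) | CC(=O)O[C@H]1CC(C)=C(CCC2=CC(=O)OC2)[C@@]2(C)C[C@@H](O)C[C@](C)(CO)[C@H]12 | target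

Total step count: 17
Longest linear sequence: 17 steps (1 and 2 to 26)

**Steps most likely to fail**

Step 15 (ring-closing enyne metathesis). The alkyne sits on a quaternary carbon, so the carbene may insert it with ruthenium on C11 instead of C9; that path leads to seven-membered endo closure or to oligomers, and closure onto the hindered 1,1-disubstituted alkene may be slow. The fallback keeps the same ring closure but delivers ruthenium to C8 by a relay. It sets out from alcohol 20. Silylation with Et3SiOTf and 2,6-lutidine gives the C6 triethylsilyl ether F1. Ozonolysis of the 1,1-disubstituted alkene (O3, CH2Cl2/MeOH, −78 °C, then PPh3; the terminal alkyne reacts far more slowly) gives the methyl ketone F2. Wittig olefination with the ylide from hex-5-enyltriphenylphosphonium bromide and NaN(SiMe3)2 gives the trisubstituted alkene with a pent-4-enyl relay arm, the relay triene F3 (E/Z mixture). Removal of the triethylsilyl group (pyridinium p-toluenesulfonate, MeOH) and acetylation (Ac2O, DMAP) give the relay acetate F4. With the second-generation Grubbs catalyst under argon, ruthenium should load at the terminal alkene of the relay arm, expel cyclopentene and so arrive on C8. The resulting carbene should insert the alkyne in the exo mode (C8–C9 bond, ruthenium on the unhindered C11) and be released as the C11=C12 vinyl group by methylene transfer from the relay terminus of the next molecule. The fallback comes back to the route at diene 22.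

Step 6 (conjugate alkynylation). Transfer of the alkynyl group to the hindered β-carbon next to C5 may be slow, so that 1,2-addition or reduction of the enone takes over. The fallback sets out from enone 9. CH2=CHMgBr with CuBr·SMe2 and Me3SiCl (THF, −78 °C), a conjugate addition that is routine for β,β-disubstituted cyclohexenones, should give from the same convex face the C10 vinyl keto lactone F5. Ozonolysis (O3, then Me2S) gives the C9 aldehyde F6. Seyferth–Gilbert homologation with the Ohira–Bestmann reagent (K2CO3, MeOH, then dilute HCl), which reacts with the aldehyde much faster than with the ketone, comes back to the route at ethynyl ketone 12.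

Step 12 (asymmetric methallylboration of the lactol). The hindered lactol may offer too little open aldehyde, and the temperature then needed may erode reagent control at C6. The fallback sets out from lactone 16. Mono-addition of 18 at −78 °C gives the hydroxy ketone F7 (in equilibrium with its cyclic hemiketal). Silylation of the primary hydroxyl of the open form (tBuMe2SiCl, imidazole) gives the β,γ-unsaturated silyl ether ketone F8. Corey–Bakshi–Shibata reduction with the (R)-2-methyl-oxazaborolidine and catecholborane (toluene, −78 °C), in which ring carbon C5 is the large and the methallyl CH2 the small substituent, should give the (6S) alcohol and comes back to the route at 20.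

**Further compounds**

F1 | step 15 | C6 triethylsilyl ether of 20 | C#C[C@@]1(C)C[C@@H](O[Si](C)(C)C(C)(C)C)C[C@](C)(CO[Si](C)(C)C(C)(C)C)[C@@H]1[C@@H](O[Si](CC)(CC)CC)CC(C)=C
F2 | step 15 | methyl ketone from ozonolysis of F1 | C#C[C@@]1(C)C[C@@H](O[Si](C)(C)C(C)(C)C)C[C@](C)(CO[Si](C)(C)C(C)(C)C)[C@@H]1[C@@H](O[Si](CC)(CC)CC)CC(C)=O
F3 | step 15 | relay triene, C8(CH3)=CH(CH2)3CH=CH2 arm, C6 triethylsilyl ether (E/Z mixture) | C#C[C@@]1(C)C[C@@H](O[Si](C)(C)C(C)(C)C)C[C@](C)(CO[Si](C)(C)C(C)(C)C)[C@@H]1[C@@H](O[Si](CC)(CC)CC)CC(C)=CCCCC=C
F4 | step 15 | relay acetate (E/Z mixture) | C#C[C@@]1(C)C[C@@H](O[Si](C)(C)C(C)(C)C)C[C@](C)(CO[Si](C)(C)C(C)(C)C)[C@@H]1[C@@H](OC(C)=O)CC(C)=CCCCC=C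
F5 | step 6 | 3a,7-dimethyl-7-vinylhexahydro-2-benzofuran-1,5-dione (racemic, vinyl α) | C=C[C@@]1(C)CC(=O)C[C@]2(C)COC(=O)[C@H]12
F6 | step 6 | 3a,7-dimethyl-1,5-dioxohexahydro-2-benzofuran-7-carbaldehyde (racemic) | O=C[C@@]1(C)CC(=O)C[C@]2(C)COC(=O)[C@H]12
F7 | step 12 | hydroxy ketone: C5 3-methylbut-3-enoyl arm, free C19 CH2OH (open form of the hemiketal) | C#C[C@@]1(C)C[C@@H](O[Si](C)(C)C(C)(C)C)C[C@](C)(CO)[C@@H]1C(=O)CC(C)=C
F8 | step 12 | C19 tert-butyldimethylsilyl ether of F7 | C#C[C@@]1(C)C[C@@H](O[Si](C)(C)C(C)(C)C)C[C@](C)(CO[Si](C)(C)C(C)(C)C)[C@@H]1C(=O)CC(C)=C
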